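Sunday's charge of G stands to Friday's as 2.31, yet at 2.50 min Sunday's L reads 26.7 % of the D charged and Friday's reads 0.4 %, which lies within the scatter, so the ratio of the L readings is far larger than the ratio of the charges.

common to all: D 0.020 M; E 13 µM

| flask | J | G | remark |
|---|---|---|---|
| Friday's | 0.018 M | 13 µM | run made earlier |
| Sunday's | 0.018 M | 30 µM | run made earlier |
| flask | 0.0180 M | 20 µM |  |

| Friday's: time / min | Friday's: L / % | Sunday's: time / min | Sunday's: L / % |
|---|---|---|---|
| 0.500 | 0.9 | 0.500 | 7.0 |
| 1.00 | 0 | 1.00 | 12.0 |
| 1.50 | 0 | 1.50 | 20.1 |
| 2.00 | 0 | 2.00 | 25.6 |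
| 2.50 | 0.4 | 2.50 | 26.7 |

(each reading ± 1 percentage point)

- factor on the rate of making L when 50 % of the D are converted if G is charged twice over
- factor on the rate when 50 % of the D are converted if G is charged at 4.0 µM instead

Friday's G equals its E, so I take E for a catalyst poison that removes G one to one. In the new flask that leaves 7.00 µM as the excess of G, the charge of G minus the charge of E. Control changes hands where the excess crosses zero: below that crossing E holds the catalyst, above it the excess turns D and J into L.

Charging 40.0 µM of G raises the excess to 27.0 µM. At equal conversion I take [D] and [J] as equal in both cases; if the rate is then first order in the excess, the factor is 3.86. With 4.0 µM of G, the charge lies below E, so I write a factor of zero.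

The weak link is the claim that Friday sits on the crossing. I reforge it from the readings: Sunday's reading at 2.00 min gives a pace of 0.128 min⁻¹ of the D charged on an excess of 17.0 µM. At that pace, Friday's last reading, taken at face value, means 0.212 µM of working G. Adding this to both excesses gives 3.77, so I stay near my figure.

The forecast gives 3.9 (from 2.6 to 6) and 0 (up to 0.03), holding that “only the excess G works”.

The flask gives a factor of 3.88 when G is charged at 40.0 µM.

    D + G ⇌ G + X (K = 1.30, k = 1.70 × 10⁵ M⁻¹ min⁻¹)
    J + G + X → G + L (k = 18000 M⁻² s⁻¹)
    D + J → Q (k = 0.260 M⁻¹ min⁻¹)
    G + E → Z (k = 78000 M⁻¹ s⁻¹)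

At 1.25 min the new flask holds 35.0 % of its catalyst as G and 65.0 % as Z, the form that G and E make together, with E at 0 %. The excess as a share of the charge is 35.0 %. With 4.0 µM of G the charge of G minus the charge of E is −9.00 µM, and the factor on the rate is −2.30 × 10⁻²⁴.

(The numbers in the tables come from a simulation from invented constants; scatter was added.)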